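**Plan**

Cuts: the acid, the ring B phenol and the aldehyde are traced back to an allyl ester, an allyl ether and a dioxolane. Ring A is then opened at C1–C2 and C3–C4, and finally the bond from the bridging oxygen to the future C6 is cut.
Enabling feature: ring A carries CO2H at C1, OMe at C2, the branched side chain at C3 and the aryloxy group at C6, with C4 and C5 bare. C1, C6, C5 and C4 map onto C3, C4, C5 and C6 of a 4-aryloxy-2-pyrone-3-carboxylate, and C2 and C3 map onto the two alkene carbons of a 2-substituted ketene dimethyl acetal.
Forward order: the ring B phenol is made from creosol in four steps and the pyrone ring from diallyl malonate and (E)-3-ethoxyacryloyl chloride in three. The two are joined through the C–O bond, ring A arises last by cycloaddition with loss of CO2 and methanol, and two deprotections follow.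
Stereochemistry: the only stereocentre comes from (R)-2-hydroxy-4-methylpentanoic acid (chiral pool). It is carried as its methyl ether through a Horner–Wittig synthesis of the ketene acetal, which never places a carbanion next to the methoxy group, and through the neutral key step.

Key step: step 13

Assumption: all compounds marked as starting materials are taken to be commercially available. The descriptor stays (R) throughout because the order O > sp2 or oxygenated carbon > CH2 > H holds at every stage.

**Route**

Step 1
Reactants: 1 2-methoxy-4-methylphenol (creosol)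
Product: 2 2-hydroxy-3-methoxy-5-methylbenzaldehyde
Conditions: MgCl2, Et3N, (CH2O)n, MeCN, reflux; aq. HCl
Reagents that add atoms: paraformaldehyde (source of formaldehyde), C=O
Why: Casnati–Skattebøl ortho-formylation, in which the magnesium phenoxide directs formaldehyde to the only free ortho position and a second formaldehyde takes up hydride to leave the aldehyde.

Step 2
Reactants: 2 2-hydroxy-3-methoxy-5-methylbenzaldehyde
Product: 3 2,3-dihydroxy-5-methylbenzaldehyde
Conditions: BBr3 (2.5 equiv), CH2Cl2, −78 °C to 0 °C; H2O
Reagents that add atoms: none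
Why: Lewis-acid cleavage of the single aryl methyl ether, a standard reaction of o-vanillin-type aldehydes, done here because no methyl ether could be removed selectively later.

Step 3
Reactants: 3 2,3-dihydroxy-5-methylbenzaldehyde
Product: 4 3-(allyloxy)-2-hydroxy-5-methylbenzaldehyde
Conditions: NaH (2.2 equiv), DMSO, rt; allyl bromide (1.0 equiv); aq. HCl quench
Reagents that add atoms: allyl bromide, C=CCBr
Why: Williamson etherification under double deprotonation, in which the 2-oxide is delocalised into and chelated by the ortho formyl group, so the more nucleophilic 3-oxide should take the single equivalent of allyl bromide.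

Step 4
Reactants: 4 3-(allyloxy)-2-hydroxy-5-methylbenzaldehyde
Product: 5 2-(allyloxy)-6-(1,3-dioxolan-2-yl)-4-methylphenol
Conditions: ethylene glycol, TsOH·H2O (cat.), toluene, Dean–Stark; Et3N quench
Reagents that add atoms: ethylene glycol, OCCO
Why: Acid-catalysed acetalisation with azeotropic removal of water, known for salicylaldehydes; it shields the aldehyde from the nucleophilic ketene acetal and makes the phenoxide more nucleophilic.

Step 5
Reactants: 6 diallyl malonate; 7 (E)-3-ethoxyacryloyl chloride
Product: 8 diallyl 2-[(E)-3-ethoxyacryloyl]malonate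
Conditions: MgCl2, Et3N (2.1 equiv), MeCN, 0 °C; then 7, 0 °C to rt; aq. HCl
Reagents that add atoms: none
Why: Magnesium-mediated C-acylation of a malonate, in which the chelated enolate reacts at carbon with the acid chloride much faster than at the vinylogous ester terminus, and the acidic product is held as its magnesium chelate.

Step 6
Reactants: 8 diallyl 2-[(E)-3-ethoxyacryloyl]malonate
Product: 10 allyl 4-hydroxy-2-oxo-2H-pyran-3-carboxylate, via diallyl 2-(3-oxopropanoyl)malonate 9 (not isolated)
Conditions: TsOH·H2O (1.2 equiv), MeCN, 60 °C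
Reagents that add atoms: water, O
Why: Acid hydrolysis of the vinylogous ester followed by lactonisation of a 3,5-dioxo ester, the standard closure of 4-hydroxy-2-pyrones: the Z enol of the unmasked formyl group attacks one ester carbonyl and expels allyl alcohol.

Step 7
Reactants: 10 allyl 4-hydroxy-2-oxo-2H-pyran-3-carboxylate
Product: 11 allyl 4-chloro-2-oxo-2H-pyran-3-carboxylate
Conditions: (COCl)2 (1.5 equiv), DMF (cat.), CH2Cl2, 0 °C to 40 °C
Reagents that add atoms: oxalyl chloride, O=C(Cl)C(=O)Cl
Why: Vilsmeier-type deoxychlorination of a vinylogous acid, as practised on cyclic 1,3-diones and 4-hydroxycoumarin-3-carboxylates; a chloride is preferred to a sulfonate because a phenoxide cannot attack it at sulfur.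

Step 8
Reactants: 5 2-(allyloxy)-6-(1,3-dioxolan-2-yl)-4-methylphenol; 11 allyl 4-chloro-2-oxo-2H-pyran-3-carboxylate
Product: 12 allyl 4-[2-(allyloxy)-6-(1,3-dioxolan-2-yl)-4-methylphenoxy]-2-oxo-2H-pyran-3-carboxylate
Conditions: K2CO3 (dry, powdered), MeCN, 0 °C to rt
Reagents that add atoms: none
Why: Addition–elimination (vinylogous acyl substitution) at pyrone C4, which is β to both the lactone and the ester carbonyl and bears the leaving group, so attack there is irreversible while attack at C6 is not.

Step 9
Reactants: 13 (R)-2-hydroxy-4-methylpentanoic acid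
Product: 14 methyl (R)-2-methoxy-4-methylpentanoate
Conditions: MeI (excess), Ag2O, 4 Å MS, Et2O, rt, dark
Reagents that add atoms: iodomethane, CI
Why: Purdie methylation converts the hydroxyl and carboxyl groups together under essentially non-basic conditions, so the α-stereocentre should not enolise.

Step 10
Reactants: 14 methyl (R)-2-methoxy-4-methylpentanoate
Product: 15 (R)-2-methoxy-4-methylpentanal
Conditions: iBu2AlH (1.05 equiv), Et2O, −78 °C; aq. potassium sodium tartrate; dried solution used at once
Reagents that add atoms: none
Why: Partial reduction of an ester, in which the aluminium hemiacetal, stabilised by chelation to the α-methoxy group, survives at −78 °C and releases the configurationally intact aldehyde only on work-up.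

Step 11
Reactants: 16 chlorodiphenylphosphine; 17 trimethyl orthoformate
Product: 18 (dimethoxymethyl)diphenylphosphine oxide
Conditions: neat, 0 °C to 60 °C
Reagents that add atoms: none
Why: Michaelis–Arbuzov-type reaction of the P–Cl compound with the orthoester, driven by formation of the P=O bond and escape of chloromethane.

Step 12
Reactants: 15 (R)-2-methoxy-4-methylpentanal; 18 (dimethoxymethyl)diphenylphosphine oxide
Product: 20 (R)-1,1,3-trimethoxy-5-methylhex-1-ene, via lithium alkoxide adduct 19 (not isolated)
Conditions: 18, LiN(iPr)2, THF, −100 °C; 15, −100 °C to −78 °C; KOtBu, −78 °C to rt; pentane, filtration, distillation from base-washed glass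
Reagents that add atoms: none
Why: Horner–Wittig olefination with a (dialkoxymethyl)phosphine oxide, a known route to ketene O,O-acetals: the potassium alkoxide loses diphenylphosphinate by syn elimination, the carbinol centre of 19 disappears, the two equal methoxy groups rule out E/Z isomers, and no enolate with a β-methoxy leaving group is ever formed.

Step 13
Reactants: 12 allyl 4-[2-(allyloxy)-6-(1,3-dioxolan-2-yl)-4-methylphenoxy]-2-oxo-2H-pyran-3-carboxylate; 20 (R)-1,1,3-trimethoxy-5-methylhex-1-ene
Product: 23 allyl 6-[2-(allyloxy)-6-(1,3-dioxolan-2-yl)-4-methylphenoxy]-2-methoxy-3-[(R)-1-methoxy-3-methylbutyl]benzoate, via bridged lactone cycloadduct 21 (not isolated), via 6,6-dimethoxycyclohexadiene 22 (not isolated)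
Conditions: 20 (3 equiv), K2CO3 (solid), toluene, sealed tube, 80 °C then 110 °C
Reagents that add atoms: none
Why: The HOMO of the ketene acetal and the pyrone LUMO, lowered by the C3 ester, combine in an inverse-electron-demand Diels–Alder reaction across pyrone C3 and C6 (concerted but strongly asynchronous, at the limit stepwise through a dimethoxycarbenium/malonate-type zwitterion) to give the 2-oxabicyclo[2.2.2]octenone 21. Retro-[4+2] loss of CO2 gives diene 22 and 1,2-elimination of methanol aromatises it, the closest known reaction type being the cycloaddition of 3-alkoxycarbonyl-2-pyrones with 1,1-dialkoxyalkenes to give 2-alkoxybenzoates. Ring A is closed by an intermolecular [4+2] cycloaddition that forms C3–C4 and C1–C2 in one event, with four ring atoms from the pyrone and two from the acetal. No stereocentre is created in the product, since the sp3 ring centres of 21 and 22 are erased on aromatisation and the exocyclic (R) centre lies outside the reacting π system and meets only neutral, base-buffered heat. The step needs regioselectivity and polarity secures it: the nucleophilic CH terminus of 20 bonds to pyrone C6, the vinylogous acceptor position of the ester and lactone carbonyls, so the acetal carbon bonds to pyrone C3, the methoxy group ends beside the ester and the side chain ends beside the methoxy group. Excess 20 takes up the liberated methanol, and a bath no hotter than 110 °C should hold back Claisen rearrangement of the aryl allyl ether.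

Step 14
Reactants: 23 allyl 6-[2-(allyloxy)-6-(1,3-dioxolan-2-yl)-4-methylphenoxy]-2-methoxy-3-[(R)-1-methoxy-3-methylbutyl]benzoate
Product: 24 6-[2-(1,3-dioxolan-2-yl)-6-hydroxy-4-methylphenoxy]-2-methoxy-3-[(R)-1-methoxy-3-methylbutyl]benzoic acid
Conditions: Pd(PPh3)4 (5 mol %), morpholine (10 equiv), THF, rt; pH 5 buffer
Reagents that add atoms: none
Why: Tsuji–Trost deallylation, in which zerovalent palladium ionises both allyl–oxygen bonds at the allyl carbon and morpholine traps the allyl units, so the steric shielding of the 2,6-disubstituted benzoate carbonyl does not matter.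

Step 15
Reactants: 24 6-[2-(1,3-dioxolan-2-yl)-6-hydroxy-4-methylphenoxy]-2-methoxy-3-[(R)-1-methoxy-3-methylbutyl]benzoic acid
Product: 25 6-(2-formyl-6-hydroxy-4-methylphenoxy)-2-methoxy-3-[(R)-1-methoxy-3-methylbutyl]benzoic acid (target)
Conditions: 1 M HCl–THF (1:4), rt
Reagents that add atoms: water, O
Why: Mild acid hydrolysis of an aryl dioxolane, which proceeds through a dialkoxy-stabilised cation far more readily than the benzylic methyl ether can ionise, so the stereocentre should be left untouched.

**Compound list**

1 | 2-methoxy-4-methylphenol (creosol) | COc1cc(C)ccc1O | starting material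
2 | 2-hydroxy-3-methoxy-5-methylbenzaldehyde | COc1cc(C)cc(C=O)c1O | intermediate
3 | 2,3-dihydroxy-5-methylbenzaldehyde | Oc1cc(C)cc(C=O)c1O | intermediate
4 | 3-(allyloxy)-2-hydroxy-5-methylbenzaldehyde | C=CCOc1cc(C)cc(C=O)c1O | intermediate
5 | 2-(allyloxy)-6-(1,3-dioxolan-2-yl)-4-methylphenol | C=CCOc1cc(C)cc(C2OCCO2)c1O | intermediate
6 | diallyl malonate | C=CCOC(=O)CC(=O)OCC=C | starting material
7 | (E)-3-ethoxyacryloyl chloride | CCO/C=C/C(=O)Cl | starting material
8 | diallyl 2-[(E)-3-ethoxyacryloyl]malonate | CCO/C=C/C(=O)C(C(=O)OCC=C)C(=O)OCC=C | intermediate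
9 | diallyl 2-(3-oxopropanoyl)malonate (not isolated) | O=CCC(=O)C(C(=O)OCC=C)C(=O)OCC=C | intermediate
10 | allyl 4-hydroxy-2-oxo-2H-pyran-3-carboxylate | C=CCOC(=O)C1=C(O)C=COC1=O | intermediate
11 | allyl 4-chloro-2-oxo-2H-pyran-3-carboxylate | C=CCOC(=O)C1=C(Cl)C=COC1=O | intermediate
12 | allyl 4-[2-(allyloxy)-6-(1,3-dioxolan-2-yl)-4-methylphenoxy]-2-oxo-2H-pyran-3-carboxylate | C=CCOC(=O)C1=C(Oc2c(OCC=C)cc(C)cc2C3OCCO3)C=COC1=O | intermediate
13 | (R)-2-hydroxy-4-methylpentanoic acid | OC(=O)[C@@H](CC(C)C)O | starting material
14 | methyl (R)-2-methoxy-4-methylpentanoate | COC(=O)[C@@H](CC(C)C)OC | intermediate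
15 | (R)-2-methoxy-4-methylpentanal | O=C[C@@H](CC(C)C)OC | intermediate
16 | chlorodiphenylphosphine | ClP(c1ccccc1)c1ccccc1 | starting material
17 | trimethyl orthoformate | COC(OC)OC | starting material
18 | (dimethoxymethyl)diphenylphosphine oxide | COC(OC)P(=O)(c1ccccc1)c1ccccc1 | intermediate
19 | lithium (3R)-1-(diphenylphosphoryl)-1,1,3-trimethoxy-5-methylhexan-2-olate, both carbinol epimers (not isolated) | [Li+].COC(OC)(C([O-])[C@@H](CC(C)C)OC)P(=O)(c1ccccc1)c1ccccc1 | intermediate
20 | (R)-1,1,3-trimethoxy-5-methylhex-1-ene | COC(OC)=C[C@@H](CC(C)C)OC | intermediate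
21 | allyl 5-[2-(allyloxy)-6-(1,3-dioxolan-2-yl)-4-methylphenoxy]-8,8-dimethoxy-7-[(R)-1-methoxy-3-methylbutyl]-3-oxo-2-oxabicyclo[2.2.2]oct-5-ene-4-carboxylate, ring diastereomers (not isolated) | O=C1OC2C=C(Oc3c(OCC=C)cc(C)cc3C4OCCO4)C1(C(=O)OCC=C)C(OC)(OC)C2[C@@H](CC(C)C)OC | intermediate
22 | allyl 2-[2-(allyloxy)-6-(1,3-dioxolan-2-yl)-4-methylphenoxy]-6,6-dimethoxy-5-[(R)-1-methoxy-3-methylbutyl]cyclohexa-1,3-diene-1-carboxylate, C5 epimers (not isolated) | COC1(OC)C(C(=O)OCC=C)=C(Oc2c(OCC=C)cc(C)cc2C3OCCO3)C=CC1[C@@H](CC(C)C)OC | intermediate
23 | allyl 6-[2-(allyloxy)-6-(1,3-dioxolan-2-yl)-4-methylphenoxy]-2-methoxy-3-[(R)-1-methoxy-3-methylbutyl]benzoate | COc1c([C@@H](CC(C)C)OC)ccc(Oc2c(OCC=C)cc(C)cc2C3OCCO3)c1C(=O)OCC=C | intermediate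
24 | 6-[2-(1,3-dioxolan-2-yl)-6-hydroxy-4-methylphenoxy]-2-methoxy-3-[(R)-1-methoxy-3-methylbutyl]benzoic acid | COc1c([C@@H](CC(C)C)OC)ccc(Oc2c(O)cc(C)cc2C3OCCO3)c1C(=O)O | intermediate
25 | 6-(2-formyl-6-hydroxy-4-methylphenoxy)-2-methoxy-3-[(R)-1-methoxy-3-methylbutyl]benzoic acid (CNP0328949.1) | COc1c([C@@H](CC(C)C)OC)ccc(Oc2c(O)cc(C)cc2C=O)c1C(=O)O | target

**Step count**

Total step count: 15.
Longest linear sequence: 8 steps (1, 2, 3, 4, 8, 13, 14, 15).

**Steps most likely to fail**

Step 13. The 4-aryloxy donor and the branched dienophile terminus may slow the cycloaddition considerably. Several side processes could then take over: ipso attack at pyrone C4 with loss of the aryloxide, intramolecular cycloaddition of the allyl ester, Claisen rearrangement of the aryl allyl ether, or ionisation of the allylic methoxy group. The fallback changes the order of bond formation, so that ring A is made before the diaryl ether. It sets out from 10, which nBu4NBr and P2O5 in hot toluene should convert into allyl 4-bromo-2-oxo-2H-pyran-3-carboxylate F1. This more electron-poor pyrone carries no ring B and should combine with 20 at lower temperature to give allyl 6-bromo-2-methoxy-3-[(R)-1-methoxy-3-methylbutyl]benzoate F2. An Ullmann ether coupling of F2 with phenol 5 (CuI, picolinic acid, K3PO4, DMSO, 90 °C) comes back to the route at 23.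

Step 12. There are three dangers: decay of the lithiated phosphine oxide before it meets the aldehyde, reversal of the addition under KOtBu with epimerisation of the released α-methoxy aldehyde, and hydrolysis of the ketene acetal during isolation. The fallback replaces the dimethyl acetal by a silyl methyl ketene acetal made from an ester, and adds the C2 methyl group afterwards.
- Commercial methyl 5-methyl-3-oxohexanoate is reduced by Noyori hydrogenation (RuCl2[(R)-BINAP], H2, MeOH; β-keto esters need the halide complex) to methyl (R)-3-hydroxy-5-methylhexanoate F3.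
- O-Methylation (Me3OBF4, 1,8-bis(dimethylamino)naphthalene, CH2Cl2) gives methyl (R)-3-methoxy-5-methylhexanoate F4.
- Enolisation with LiN(iPr)2 in the presence of Me3SiCl at −78 °C traps the enolate before β-elimination and gives (R)-1,3-dimethoxy-5-methyl-1-(trimethylsilyloxy)hex-1-ene F5.
- The fallback sets out from pyrone 12, which is heated with F5 in toluene. Loss of CO2 and methanol should give the 2-(trimethylsilyloxy)benzoate F6.
- KF in methanol frees the 2-hydroxybenzoate F7, and MeI with K2CO3 in acetone comes back to the route at 23.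

Step 6. The lactonisation may be eroded by hydrolytic deacylation of the tricarbonyl compound, exchange of the allyl ester with liberated ethanol, and slow E to Z isomerisation ahead of ring closure. The fallback lets an acid-labile ester supply the ring oxygen under anhydrous conditions. It sets out from 7, which acylates allyl tert-butyl malonate F8 (from mono-tert-butyl malonate, allyl bromide and K2CO3) under the conditions of step 5. This gives allyl tert-butyl 2-[(E)-3-ethoxyacryloyl]malonate F9. CF3CO2H in CH2Cl2 should remove the tert-butyl group, and the carboxyl oxygen so released should add to the β-carbon of the ethoxy enone and expel ethanol, which comes back to the route at 10.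

Further compounds
F1 | step 13 | allyl 4-bromo-2-oxo-2H-pyran-3-carboxylate | C=CCOC(=O)C1=C(Br)C=COC1=O
F2 | step 13 | allyl 6-bromo-2-methoxy-3-[(R)-1-methoxy-3-methylbutyl]benzoate | COc1c([C@@H](CC(C)C)OC)ccc(Br)c1C(=O)OCC=C
F3 | step 12 | methyl (R)-3-hydroxy-5-methylhexanoate | COC(=O)C[C@@H](CC(C)C)O
F4 | step 12 | methyl (R)-3-methoxy-5-methylhexanoate | COC(=O)C[C@@H](CC(C)C)OC
F5 | step 12 | (R)-1,3-dimethoxy-5-methyl-1-(trimethylsilyloxy)hex-1-ene | COC(O[Si](C)(C)C)=C[C@@H](CC(C)C)OC
F6 | step 12 | allyl 6-[2-(allyloxy)-6-(1,3-dioxolan-2-yl)-4-methylphenoxy]-3-[(R)-1-methoxy-3-methylbutyl]-2-(trimethylsilyloxy)benzoate | C[Si](C)(C)Oc1c([C@@H](CC(C)C)OC)ccc(Oc2c(OCC=C)cc(C)cc2C3OCCO3)c1C(=O)OCC=C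
F7 | step 12 | allyl 6-[2-(allyloxy)-6-(1,3-dioxolan-2-yl)-4-methylphenoxy]-2-hydroxy-3-[(R)-1-methoxy-3-methylbutyl]benzoate | Oc1c([C@@H](CC(C)C)OC)ccc(Oc2c(OCC=C)cc(C)cc2C3OCCO3)c1C(=O)OCC=C
F8 | step 6 | allyl tert-butyl malonate | C=CCOC(=O)CC(=O)OC(C)(C)C
F9 | step 6 | allyl tert-butyl 2-[(E)-3-ethoxyacryloyl]malonate | CCO/C=C/C(=O)C(C(=O)OCC=C)C(=O)OC(C)(C)C
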